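Whether target is lost faster than starting material is used sets what stands in these flasks at the end.

all flasks: spent carrier 26 mM
- Wednesday's: starting material 0.28 M; salt in the second phase 0.30 M; capture agent 0.010 M; temperature 0 °C; run made earlier
- Friday's: starting material 0.44 M; salt in the second phase 0.30 M; capture agent 0.010 M; temperature 18 °C; run made earlier
- Sunday's: starting material 0.20 M; salt in the second phase 0.30 M; capture agent 0.015 M; temperature 0 °C; run made earlier
- midnight: starting material 0.20 M; salt in the second phase 0.300 M; capture agent 0.0100 M; temperature 5 °C; time 6.0 h; volume of the second phase over the first 0.25
- winter: starting material 0.20 M; salt in the second phase 0.300 M; capture agent 0.0100 M; temperature 30 °C; time 6.0 h; volume of the second phase over the first 0.25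

- Wednesday's (time / h: target / %, starting material / %): 0.500: 3.5, 96.4; 1.33: 10.6, 89.1; 3.00: 20.0, 78.0; 8.00: 31.3, 55.9
- Friday's (time / h: target / %, starting material / %): 0.417: 11.9, 85.8; 1.33: 17.5, 68.6; 2.50: 14.2, 57.6; 4.00: 9.4, 49.5
- Sunday's (time / h: target / %, starting material / %): 0.833: 5.8, 94.3; 2.50: 19.2, 79.3; 5.00: 29.2, 64.2; 8.00: 34.5, 50.9

(each reading ± 0.5 percentage points)

* which of the two there is more of at the end, midnight (target / over-reaction product)
* which of the two there is more of at the end, winter (target / over-reaction product)
* target at the end, in percent of the starting material charged, midnight
* target at the end, in percent of the starting material charged, winter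

- in the second phase: salt in the second phase, spent salt in the second phase; everything else is in the first
- charges count per volume of the first phase; a concentration in a rate is the amount of a species over the volume of its own phase; every rate counts per litre of the first phase
- steps under discussion: spent carrier + salt in the second phase <-> fresh carrier + spent salt in the second phase; starting material + fresh carrier -> target + spent carrier; target -> over-reaction product; spent carrier + capture agent -> trapped intermediate
- the earlier runs hold the two phases in the same ratio of volumes as the flask asked about

The quantity to carry is the loss ratio: the first-order constant for target's loss over the constant for the use of starting material, a selectivity factor for steps in a row. A ratio of one is your zero, with both constants equal. With first-order steps, target gathers while its share stands below starting material over the ratio. For first-order steps, the target share is the difference between the two exponential decays, divided by the ratio minus one.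

Turn the temperature first. The missing balance gives a loss constant of 0.0842 /h in Wednesday's run and 0.729 /h in Friday's. Early starting-material readings give use constants of 0.0828 /h and 0.283 /h. So by hand, heat raises loss more than use. The readings agree: Friday's target falls from 17.5% to 9.4%, while Wednesday's climbs to 31.3%.

Taking a constant factor per degree, rough because the charges differ, midnight has constants of 0.153 /h and 0.117 /h. Its ratio is 1.32. Winter has 3.07 /h and 0.643 /h, so its loss ratio 4.77 stands far above one.

Now turn the time. At 6.0 h, my reckoning gives midnight 31.2% target, more than its over-reaction product. It gives winter 0.558%, less than its over-reaction product.

Last, turn the capture agent. Sunday's run, with more of it and less starting material, reads 34.5% target at 8.00 h, more than Wednesday's.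

The forecast says target and 30% for midnight, and over-reaction product and 1% for winter, where “target sits at quasi-steady state”.

The flasks give target at 31.9% for midnight, and over-reaction product with 0.745% target for winter.

    spent carrier + salt in the second phase ⇌ fresh carrier + spent salt in the second phase (K = 0.550, k = 0.0892 /M/min, Ea = 67.0 kJ/mol, ΔH = −9.00 kJ/mol)
    starting material + fresh carrier → target + spent carrier (k = 0.163 /M/min, Ea = 55.0 kJ/mol)
    target → over-reaction product (k = 0.00257 /min, Ea = 83.0 kJ/mol)
    spent carrier + capture agent → trapped intermediate (k = 0.0362 /M/min, Ea = 66.0 kJ/mol)
    (constants at 5 °C)

You still have 8.46% starting material in winter at 6.0 h, beside 90.8% over-reaction product. Its fall from 19.0% at 3.00 h gives a late use constant of 0.270 /h, so the ratio in that stretch is 11.4. Starting material over that ratio minus one is 0.813% target. With the early ratio, the same winter flask read at 1.5 h comes to 9.85% target, and it holds 7.78%.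

The earlier runs and the new flask are simulated with constants of no real substance; scatter was added.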